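**Plan**
Retrosynthesis: the nine O-benzyl groups come off last. Before that the upper pyran ring C is cut at C4-C4a, C3-C4 and O1-C2 together, leaving an 8-formylcatechin ether, a phloroglucinol diether and a 3,4-dioxygenated styrene.
Enabling feature: upper C4 is a diarylmethine ortho to the oxygen O1 on upper ring A. O1-C8a-C4a-C4 is therefore a masked ortho-quinone methide (a 1-oxadiene), C2-C3 with ring B is a masked styrene, and C4 is the former formyl carbon on C8 of the lower ring A.
Forward: the lower flavan is taken intact from (+)-catechin and formylated at C8 in four steps. Each small partner takes one step, the three-component step closes the only new ring, and hydrogenolysis ends the route.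
Stereochemistry: lower C2 (R) and C3 (S) come with (+)-catechin. Upper C4 (S) comes from the methide face selected by a chiral phosphoric acid together with the catechin unit, and upper C2 (S) follows from C4 through 2,4-cis ring closure.

Key step: step 7

Assumption: precedent does not show which antipode of the phosphoric acid is matched with the catechin unit, so both are to be run, and the cycloadduct configuration (NOE for 2,4-cis, circular dichroism for the sense at C4) is to be proven before the last step.

**Step 1**
Reactants: 1 (+)-catechin
Product: 2 5,7,3',4'-tetra-O-benzyl-(+)-catechin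
Conditions: BnBr (4.4 equiv), K2CO3, DMF, 0 °C to rt
Reagents that add atoms: benzyl bromide, BrCc1ccccc1
Why: Williamson etherification in which K2CO3 deprotonates only the four phenols, so the secondary 3-OH stays free, and the weak base at or below room temperature avoids the C2 epimerisation that catechin phenolates suffer under stronger base.

**Step 2**
Reactants: 2 5,7,3',4'-tetra-O-benzyl-(+)-catechin
Product: 3 3,5,7,3',4'-penta-O-benzyl-(+)-catechin
Conditions: NaH, BnBr, n-Bu4NI (cat), THF, 0 °C to rt
Reagents that add atoms: benzyl bromide, BrCc1ccccc1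
Why: Williamson etherification of the remaining alcohol through its sodium alkoxide, and with all phenols capped no ring opening to a quinone methide is possible, so C2 and C3 stay untouched.

**Step 3**
Reactants: 3 3,5,7,3',4'-penta-O-benzyl-(+)-catechin
Product: 4 8-bromo-3,5,7,3',4'-penta-O-benzyl-(+)-catechin
Conditions: NBS (1.0 equiv), CH2Cl2, -78 °C to 0 °C, dark
Reagents that add atoms: N-bromosuccinimide, O=C1CCC(=O)N1Br
Why: Electrophilic aromatic bromination, in which ring A is by far the most electron-rich arene and C8 of 5,7-di-O-benzyl flavan-3-ols reacts ahead of C6 with one equivalent of NBS at low temperature, a selectivity well established for benzylated catechins.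

**Step 4**
Reactants: 4 8-bromo-3,5,7,3',4'-penta-O-benzyl-(+)-catechin
Product: 6 8-formyl-3,5,7,3',4'-penta-O-benzyl-(+)-catechin, via 8-lithio-penta-O-benzylcatechin 5 (not isolated)
Conditions: n-BuLi (1.1 equiv), THF, -78 °C; DMF (5 equiv), -78 °C to 0 °C; H2O
Reagents that add atoms: N,N-dimethylformamide, CN(C)C=O
Why: Bromine-lithium exchange outruns benzylic deprotonation at -78 °C, and aryllithium 5, a nucleophile already used in this compound class, is formylated by DMF (Bouveault aldehyde synthesis), the hemiaminal alkoxide collapsing on aqueous quench.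

**Step 5**
Reactants: 7 phloroglucinol
Product: 8 3,5-dibenzyloxyphenol
Conditions: BnBr (2.0 equiv), K2CO3, DMF, rt
Reagents that add atoms: benzyl bromide, BrCc1ccccc1
Why: Williamson etherification with two equivalents of halide gives a statistical set of ethers from which the diether is taken by chromatography, while the weak base at room temperature keeps C-benzylation of the ambident phloroglucinolate low.

**Step 6**
Reactants: 9 3,4-dibenzyloxybenzaldehyde
Product: 10 3,4-dibenzyloxystyrene
Conditions: Ph3PCH3Br, KOt-Bu, THF, 0 °C to rt
Reagents that add atoms: methyltriphenylphosphonium bromide, C[P+](c1ccccc1)(c1ccccc1)c1ccccc1.[Br-]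
Why: Wittig methylenation of a non-enolisable aryl aldehyde with the non-stabilised ylide, to which the benzyl ethers are inert.

**Step 7**
Reactants: 6 8-formyl-3,5,7,3',4'-penta-O-benzyl-(+)-catechin; 8 3,5-dibenzyloxyphenol; 10 3,4-dibenzyloxystyrene
Product: 13 nona-O-benzyl derivative of the target, via diarylcarbinol 11 (not isolated), via ortho-quinone methide 12 (not isolated)
Conditions: 6 (1.0 equiv), 10 (3 equiv), 3,3'-bis(2,4,6-triisopropylphenyl)-1,1'-binaphthyl-2,2'-diyl hydrogen phosphate (10 mol %, whichever antipode gives 13 as drawn), 4 Å MS, toluene, 0 °C; 8 (1.1 equiv) added over 6 h; then rt; chromatography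
Reagents that add atoms: none
Why: Proposed new method: the phosphoric acid, hydrogen-bonded at once to the OH of 8 and to the formyl oxygen of 6, should deliver the ortho carbon of 8 to the aldehyde (Friedel-Crafts hydroxyalkylation, C4-C4a), carbinol 11 with its two trioxygenated rings ionises and loses water to the ortho-quinone methide 12, held by the catalyst as a hydrogen-bonded ion pair, and the CH2 terminus of 10 then bonds to C4 (C3-C4) while O1 captures the para-benzyloxy-stabilised positive charge growing at C2 (O1-C2). The closest known reaction types are the achiral acid-catalysed three-component chroman synthesis from an electron-rich phenol, an aryl aldehyde and a styrene, and the chiral phosphoric acid catalysed [4+2] additions of ortho-quinone methides released from ortho-hydroxybenzhydrols; untested is their merger with a styrene that offers the catalyst no hydrogen-bond donor and with a 2,6-dioxygenated aldehyde. The upper pyran ring C closes by an intermolecular, asynchronous inverse-electron-demand oxa-[4+2] cycloaddition of the 1-oxadiene O1=C8a-C4a=C4 with the alkene C3=C2, which in its stepwise limit ends as a 6-exo-trig capture of the benzylic cation by O1. C4 (S) is decided by the face of 12 open to the alkene: the 2,4,6-triisopropylphenyl wall of the phosphate anchored at O1 covers one face, and the catechin ring, twisted out of the methide plane with its own C2 aryl group on one side, adds a substrate bias that one catalyst antipode should reinforce. C2 (S) follows from C4, since endo approach of the aryl group and, in the stepwise limit, closure through a half-chair with both aryl groups pseudo-equatorial lead to the 2,4-cis isomer, and reversible ionisation of the C2-O1 bond under the acid lets trans material drain to cis. The step needs ortho over para attack (two ortho sites next to the catalyst-binding OH against one para site walled in by two benzyloxy groups, whose adduct cannot cyclise and reverts), cycloaddition over a second arylation (C4 of 12 is hemmed in by 5-OBn and the two ortho oxygens of the catechin ring, so that the slim CH2 terminus, kept in excess while 8 is fed slowly, wins over a flanked arene carbon) and head-to-tail regiochemistry (fixed by the polarity of the oxadiene and the donor-substituted styrene), and every stereoisomer that still forms is a diastereomer of 13 that chromatography removes.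

**Step 8**
Reactants: 13 nona-O-benzyl derivative of the target
Product: 14 CNP0180676.1
Conditions: H2 (1 atm), 20 % Pd(OH)2/C, THF/MeOH/H2O, rt; filtration and lyophilisation under Ar
Reagents that add atoms: none
Why: Hydrogenolysis of the eight aryl benzyl ethers and the one alkyl benzyl ether under neutral conditions at atmospheric pressure is the standard last step for benzylated proanthocyanidins, leaving the cyclic C2-O1 bonds, the C4-C8 link and all four stereocentres untouched.

**Compound list**
1 | (+)-catechin, (2R,3S)-2-(3,4-dihydroxyphenyl)chroman-3,5,7-triol | Oc1cc(O)c2c(c1)O[C@H](c1ccc(O)c(O)c1)[C@@H](O)C2 | starting material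
2 | 5,7,3',4'-tetra-O-benzyl-(+)-catechin (2R,3S), 3-OH free | C(c1ccccc1)Oc1cc(OCc3ccccc3)c2c(c1)O[C@H](c1ccc(OCc3ccccc3)c(OCc3ccccc3)c1)[C@@H](O)C2 | intermediate
3 | 3,5,7,3',4'-penta-O-benzyl-(+)-catechin (2R,3S) | C(c1ccccc1)Oc1cc(OCc3ccccc3)c2c(c1)O[C@H](c1ccc(OCc3ccccc3)c(OCc3ccccc3)c1)[C@@H](OCc1ccccc1)C2 | intermediate
4 | 8-bromo-3,5,7,3',4'-penta-O-benzyl-(+)-catechin (2R,3S) | Brc1c(OCc3ccccc3)cc(OCc3ccccc3)c2c1O[C@H](c1ccc(OCc3ccccc3)c(OCc3ccccc3)c1)[C@@H](OCc1ccccc1)C2 | intermediate
5 | 8-lithio-3,5,7,3',4'-penta-O-benzyl-(+)-catechin (2R,3S), not isolated | [Li]c1c(OCc3ccccc3)cc(OCc3ccccc3)c2c1O[C@H](c1ccc(OCc3ccccc3)c(OCc3ccccc3)c1)[C@@H](OCc1ccccc1)C2 | intermediate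
6 | 8-formyl-3,5,7,3',4'-penta-O-benzyl-(+)-catechin (2R,3S) | O=Cc1c(OCc3ccccc3)cc(OCc3ccccc3)c2c1O[C@H](c1ccc(OCc3ccccc3)c(OCc3ccccc3)c1)[C@@H](OCc1ccccc1)C2 | intermediate
7 | phloroglucinol, benzene-1,3,5-triol | Oc1cc(O)cc(O)c1 | starting material
8 | 3,5-dibenzyloxyphenol | Oc1cc(OCc2ccccc2)cc(OCc2ccccc2)c1 | intermediate
9 | 3,4-dibenzyloxybenzaldehyde | O=Cc1ccc(OCc2ccccc2)c(OCc2ccccc2)c1 | starting material
10 | 3,4-dibenzyloxystyrene | C=Cc1ccc(OCc2ccccc2)c(OCc2ccccc2)c1 | intermediate
11 | (2-hydroxy-4,6-dibenzyloxyphenyl)(penta-O-benzylcatechin-8-yl)methanol, both carbinol epimers, not isolated | OC(c1c(O)cc(OCc3ccccc3)cc1OCc1ccccc1)c1c(OCc3ccccc3)cc(OCc3ccccc3)c2c1O[C@H](c1ccc(OCc3ccccc3)c(OCc3ccccc3)c1)[C@@H](OCc1ccccc1)C2 | intermediate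
12 | 3,5-dibenzyloxy-6-[(penta-O-benzylcatechin-8-yl)methylidene]cyclohexa-2,4-dien-1-one, alkene geometry interconverting under the acid, not isolated | O=C1C=C(OCc3ccccc3)C=C(OCc3ccccc3)C1=Cc1c(OCc3ccccc3)cc(OCc3ccccc3)c2c1O[C@H](c1ccc(OCc3ccccc3)c(OCc3ccccc3)c1)[C@@H](OCc1ccccc1)C2 | intermediate
13 | nona-O-benzyl derivative of the target: 2,4-cis-5,7,3',4'-tetrabenzyloxyflavan bound through C4 to C8 of (2R,3S)-penta-O-benzylcatechin | C(c1ccccc1)Oc1cc(OCc3ccccc3)c2c(c1)O[C@H](c1ccc(OCc3ccccc3)c(OCc3ccccc3)c1)C[C@@H]2c1c(OCc3ccccc3)cc(OCc3ccccc3)c2c1O[C@H](c1ccc(OCc3ccccc3)c(OCc3ccccc3)c1)[C@@H](OCc1ccccc1)C2 | intermediate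
14 | CNP0180676.1: 2,4-cis-5,7,3',4'-tetrahydroxyflavan bound through C4 to C8 of (2R,3S)-catechin | Oc1cc(O)c2c(c1)O[C@H](c1ccc(O)c(O)c1)C[C@@H]2c1c(O)cc(O)c2c1O[C@H](c1ccc(O)c(O)c1)[C@@H](O)C2 | target

**Totals**
Total step count: 8.
Longest linear sequence: 6 (steps 1, 2, 3, 4, 7, 8).

**Steps most likely to fail**

1. Step 7 (the labelled step).
- What may go wrong: hydroxyalkylation of the hindered, donor-rich aldehyde may be slow. A second phenol may intercept the methide. The acid may oligomerise the styrene. Face selection may be weak, or material may leak into the 2,4-trans series.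
- Fallback: a formal [3+3] route built from known reactions, setting out from 6 and 8 and coming back at 14. Claisen-Schmidt condensation of 6 with purchased 3,4-dibenzyloxyacetophenone (CC(=O)c1ccc(OCc2ccccc2)c(OCc2ccccc2)c1; KOH, EtOH/THF) should give the chalcone (E)-1-(3,4-dibenzyloxyphenyl)-3-(penta-O-benzylcatechin-8-yl)prop-2-en-1-one F1, in which C2, C3 and ring B are already bound to C4. Friedel-Crafts conjugate addition of the ortho carbon of 8, catalysed by p-toluenesulfonic acid, followed by cyclodehydration of the hemiketal, is the known phenol-plus-chalcone synthesis of 2,4-diaryl-4H-chromenes. It should give (4S)-5,7-dibenzyloxy-2-(3,4-dibenzyloxyphenyl)-4-(penta-O-benzylcatechin-8-yl)-4H-chromene F2 together with its C4 epimer, a diastereomer that is separated. Hydrogenation over Pd(OH)2/C should add hydrogen to the C2=C3 enol ether from the face away from the C4 aryl group. That fixes the 2,4-cis relation and removes the nine benzyl groups in the same operation.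

2. Step 4.
- What may go wrong: a neighbouring OCH2Ph group may transfer a proton to the aryllithium, with Wittig rearrangement following. The alkyl bromide formed in the exchange may butylate it. Adventitious protonation may return the debrominated arene.
- Fallback: electrophilic instead of organometallic formylation, setting out from 3 and coming back at 6, which also bypasses step 3. Vilsmeier-Haack reaction (POCl3, DMF, 0 °C to 50 °C; aq NaOAc) on the 1,3,5-trioxygenated ring A should attack C8 in preference to C6, as other electrophiles do, and the minor regioisomer is removed by chromatography. No compound outside the compound list is made on this way (F0).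

3. Step 8.
- What may go wrong: the reaction may stall at partly benzylated stages as the polarity changes. The benzylic C2-O1 bonds may open reductively, most easily in the 3-deoxy upper unit. The catechol rings may oxidise in air during isolation.
- Fallback: non-reductive Lewis acid debenzylation, setting out from 13 and coming back at 14. BCl3 with pentamethylbenzene as cation scavenger (CH2Cl2, -78 °C, MeOH quench) cleaves aryl and alkyl benzyl ethers without hydrogen or metal surface, and the low temperature is meant to spare the acid-labile C4-C8 link. No compound outside the compound list is made on this way (F0).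

**Further compounds**
F1 | step 7 | (E)-1-(3,4-dibenzyloxyphenyl)-3-(penta-O-benzylcatechin-8-yl)prop-2-en-1-one | O=C(/C=C/c1c(OCc3ccccc3)cc(OCc3ccccc3)c2c1O[C@H](c1ccc(OCc3ccccc3)c(OCc3ccccc3)c1)[C@@H](OCc1ccccc1)C2)c1ccc(OCc2ccccc2)c(OCc2ccccc2)c1
F2 | step 7 | (4S)-5,7-dibenzyloxy-2-(3,4-dibenzyloxyphenyl)-4-(penta-O-benzylcatechin-8-yl)-4H-chromene | C(c1ccccc1)Oc1cc(OCc3ccccc3)c2c(c1)OC(c1ccc(OCc3ccccc3)c(OCc3ccccc3)c1)=C[C@@H]2c1c(OCc3ccccc3)cc(OCc3ccccc3)c2c1O[C@H](c1ccc(OCc3ccccc3)c(OCc3ccccc3)c1)[C@@H](OCc1ccccc1)C2
F0 | step 4 | none | none
F0 | step 8 | none | none
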